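## Retrosynthetic overview

1. The lactone ring is formed last. A C12 carboxylate opens a 6α,7α-epoxide at C6 with inversion, which gives 6β-O and 7α-OH. The epoxide itself is placed by the 8α-hydroxyl group.
2. The C7–C11 bond comes from a Negishi coupling of the C6=C7 enol triflate with an α-zincated acrylate.
3. The C7 ketone and 8α-OH come from epoxidation of a C7 methyl enol ether. The 9β-O comes from 1,2-reduction of a vinylogous ester and is then angeloylated.
4. Vinyl and isopropenyl come from one double Wittig methylenation of a formyl and an acetyl group.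
5. The carbocycle is formed first. A hydrogen-bond-catalysed asymmetric Diels–Alder reaction of Brassard's diene with (E)-2-methyl-4-oxopent-2-enal sets C5 and C10.

Assumption: elemane numbering is used (ring C5–C10; C10 carries the methyl and the C1=C2 vinyl group; C5 carries the isopropenyl group; lactone carbons are C11–C13). β is the ring face that carries the C10 methyl group. Absolute configuration is as written in the SMILES.

## Route

Step 1
Reactants: 1 methylglyoxal (40 wt % in water); 2 2-(triphenylphosphoranylidene)propanal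
Product: 3 (2E)-2-methyl-4-oxopent-2-enal
Conditions: 1 (1.5 equiv), CH2Cl2/H2O, 23 °C, 16 h
Reagents that add atoms: none
Why: Wittig olefination with a stabilised ylide takes only the much more electrophilic aldehyde carbonyl of 1 and gives the E alkene, so acetyl and formyl end up trans.

Step 2
Reactants: 4 methyl (2E)-3-methoxybut-2-enoate
Product: 5 (1E)-1,3-dimethoxy-1-(trimethylsilyloxy)buta-1,3-diene (Brassard diene)
Conditions: LiN(iPr)2 (1.1 equiv), THF, −78 °C; Me3SiCl (1.2 equiv), −78 → 0 °C
Reagents that add atoms: chlorotrimethylsilane, C[Si](C)(C)Cl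
Why: γ-Deprotonation of the vinylogous carbonate followed by O-silylation of the extended enolate (silyl ketene acetal formation) gives the diene.

Step 3
Reactants: 3 (2E)-2-methyl-4-oxopent-2-enal; 5 Brassard diene
Product: 7 (1R,2R)-2-acetyl-4-methoxy-1-methyl-6-oxocyclohex-4-ene-1-carbaldehyde, via silyl methyl ketal cycloadduct 6 (not isolated)
Conditions: (4R,5R)-2,2-dimethyl-α,α,α′,α′-tetra(1-naphthyl)-1,3-dioxolane-4,5-dimethanol (20 mol %), toluene, 4 Å MS, −78 → −40 °C, 48 h; then CF3CO2H (5 mol %), CH2Cl2, −20 °C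
Reagents that add atoms: none
Why: Proposed new method: a hydrogen-bond-catalysed enantioselective carbo-Diels–Alder reaction of a 1,1,3-trioxygenated diene with a trisubstituted ene-dicarbonyl, in which the internally hydrogen-bonded TADDOL hydroxyl binds the formyl oxygen (the only carbonyl whose activation makes the unhindered C5 electrophilic), the CH2 terminus of 5 bonds to C5 and the ketene-acetal carbon to C10 in one asynchronous suprafacial event so that the E geometry of 3 becomes the trans C5-acetyl/C10-formyl relation, a naphthyl wall blocks one face of the bound enal and so sets both stereocentres (the antipodal diol gives ent-7), no diene terminus stays stereogenic so no endo/exo question arises, and loss of Me3SiOMe from 6 leaves the vinylogous ester; the closest known reaction types are the TADDOL-catalysed Diels–Alder reaction of 1-amino-3-siloxydienes with α-substituted acroleins and the TADDOL-catalysed hetero-Diels–Alder reaction of diene 5 with aldehydes.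

Step 4
Reactants: 7 (1R,2R)-2-acetyl-4-methoxy-1-methyl-6-oxocyclohex-4-ene-1-carbaldehyde
Product: 8 (5S,6S)-6-ethenyl-3-methoxy-6-methyl-5-(prop-1-en-2-yl)cyclohex-2-en-1-one
Conditions: Ph3PCH3Br (3.5 equiv), KN(SiMe3)2 (3.3 equiv), THF, 0 °C; then 7 added at −78 °C, → 23 °C
Reagents that add atoms: methyltriphenylphosphonium bromide, C[P+](c1ccccc1)(c1ccccc1)c1ccccc1.[Br-]
Why: Double Wittig methylenation works because the aldehyde reacts at once at −78 °C (before any ketone enolate could add to it), the methyl ketone reacts on warming, and the hindered vinylogous ester carbonyl is inert, while the C5 substituent is already in the stable trans equatorial position.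

Step 5
Reactants: 8 (5S,6S)-6-ethenyl-3-methoxy-6-methyl-5-(prop-1-en-2-yl)cyclohex-2-en-1-one
Product: 9 (1S,5S,6S)-6-ethenyl-3-methoxy-6-methyl-5-(prop-1-en-2-yl)cyclohex-2-en-1-ol (9β-OH)
Conditions: iBu2AlH (1.2 equiv), CH2Cl2, −78 °C; aq. potassium sodium tartrate work-up, no acid
Reagents that add atoms: none
Why: This is the 1,2-reduction of a vinylogous ester (the first half of a Stork–Danheiser sequence, stopped at the allylic alcohol), in which hydride arrives from the α face, anti to the pseudo-axial C10 methyl group, and gives the equatorial 9β-alcohol.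

Step 6
Reactants: 9 the 9β-alcohol; 10 angelic acid ((2Z)-2-methylbut-2-enoic acid)
Product: 12 (1S,5S,6S)-6-ethenyl-3-methoxy-6-methyl-5-(prop-1-en-2-yl)cyclohex-2-en-1-yl (2Z)-2-methylbut-2-enoate, via mixed anhydride 11 (not isolated)
Conditions: 10, 2,4,6-Cl3C6H2COCl, Et3N, toluene, 23 °C; then 9, DMAP, 60 °C
Reagents that add atoms: none
Why: Yamaguchi esterification acylates the only free hydroxyl group under basic conditions that the acid-labile enol ether tolerates, and this mixed anhydride transfers the angeloyl group without Z to E isomerisation.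

Step 7
Reactants: 12 the 9β-angelate enol ether
Product: 15 (1R,2S,5S,6S)-6-ethenyl-6-methyl-3-oxo-5-(prop-1-en-2-yl)-2-(triethylsilyloxy)cyclohexyl (2Z)-2-methylbut-2-enoate, via methoxy epoxide 13 (not isolated), via ketol 14 (not isolated)
Conditions: dimethyldioxirane (1.05 equiv), acetone/CH2Cl2, −78 → −20 °C; H2O (5 equiv), 0 °C; concentrate, toluene azeotrope; Et3SiOTf, 2,6-lutidine, CH2Cl2, −78 °C
Reagents that add atoms: dimethyldioxirane, CC1(C)OO1; water, O; triethylsilyl trifluoromethanesulfonate, CC[Si](CC)(CC)OS(=O)(=O)C(F)(F)F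
Why: This Rubottom-type oxidation is chemoselective because the enol ether is by far the most electron-rich alkene, it is attacked from the α face (anti to the 9β-ester and to the syn-axial C10 methyl group), hydrolysis of the methoxy epoxide gives the C7 ketone with the equatorial 8α-OH, and that hydroxyl is then silylated in the same flask.

Step 8
Reactants: 15 the 8α-silyloxy ketone
Product: 16 (1R,2S,5S,6S)-6-ethenyl-6-methyl-5-(prop-1-en-2-yl)-2-(triethylsilyloxy)-3-(trifluoromethylsulfonyloxy)cyclohex-3-en-1-yl (2Z)-2-methylbut-2-enoate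
Conditions: KN(SiMe3)2 (1.1 equiv), THF, −78 °C, 20 min; Comins reagent (1.2 equiv), −78 °C
Reagents that add atoms: N-(5-chloropyridin-2-yl)bis(trifluoromethanesulfonimide) (Comins reagent), O=S(=O)(N(c1ccc(Cl)cn1)S(=O)(=O)C(F)(F)F)C(F)(F)F
Why: Kinetic deprotonation takes the C6 methylene rather than the tertiary, silyloxy-shielded C8–H (whose removal would expel the angelate), and O-triflation fixes the C6=C7 enol triflate.

Step 9
Reactants: 17 2-bromoacrylic acid; 18 2-(trimethylsilyl)ethanol
Product: 19 2-(trimethylsilyl)ethyl 2-bromoacrylate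
Conditions: DCC (1.05 equiv), DMAP (5 mol %), CH2Cl2, 0 → 23 °C
Reagents that add atoms: none
Why: Steglich esterification gives a fluoride-labile ester of the C11–C13 building block.

Step 10
Reactants: 16 the enol triflate; 19 2-(trimethylsilyl)ethyl 2-bromoacrylate
Product: 21 (1R,2R,5S,6S)-6-ethenyl-6-methyl-5-(prop-1-en-2-yl)-2-(triethylsilyloxy)-3-{3-oxo-3-[2-(trimethylsilyl)ethoxy]prop-1-en-2-yl}cyclohex-3-en-1-yl (2Z)-2-methylbut-2-enoate, via vinylzinc bromide 20 (not isolated)
Conditions: 19, Zn dust (activated), LiCl, THF, 23 °C; then 16, Pd(PPh3)4 (5 mol %), THF, 45 °C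
Reagents that add atoms: none
Why: Negishi coupling of an α-(alkoxycarbonyl)vinylzinc halide with an alkenyl triflate forms the C7–C11 bond under neutral conditions that leave both esters and the silyl ether untouched.

Step 11
Reactants: 21 the silyl-protected diene ester
Product: 22 (1R,2R,5S,6S)-6-ethenyl-2-hydroxy-6-methyl-5-(prop-1-en-2-yl)-3-{3-oxo-3-[2-(trimethylsilyl)ethoxy]prop-1-en-2-yl}cyclohex-3-en-1-yl (2Z)-2-methylbut-2-enoate
Conditions: PPTS (20 mol %), MeOH, 0 → 23 °C
Reagents that add atoms: none
Why: Mild acid-catalysed methanolysis removes the triethylsilyl ether only, so the acid stays masked and cannot lactonise onto the freed 8-OH.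

Step 12
Reactants: 22 the 8α-allylic alcohol
Product: 24 target CNP0114166.3 (5S,6S,7S,8S,9R,10S)-9-angeloyloxy-7,8-dihydroxyelema-1,3,11(13)-trien-12,6-olide, via epoxy ester 23 (not isolated)
Conditions: VO(acac)2 (5 mol %), tBuOOH (1.1 equiv, decane), CH2Cl2, 0 °C; then Bu4NF (1.5 equiv), THF, 0 → 23 °C; AcOH quench
Reagents that add atoms: tert-butyl hydroperoxide, CC(C)(C)OO
Why: Vanadium-catalysed hydroxyl-directed epoxidation touches only the allylic C6=C7 alkene and adds oxygen syn to the 8α-OH, fluoride then frees the carboxylate on the β face, which opens the epoxide at C6 with inversion (the usual β,γ-epoxy acid to β-hydroxy-γ-lactone closure), and this sets 6β-O and 7α-OH and closes the cis-fused α-methylene lactone (a Payne shift is impossible because the hydroxyl and the epoxide oxygen are cis).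

## Compound list

1 | methylglyoxal | CC(=O)C=O | starting material
2 | 2-(triphenylphosphoranylidene)propanal | CC(C=O)=P(c1ccccc1)(c1ccccc1)c1ccccc1 | starting material
3 | (2E)-2-methyl-4-oxopent-2-enal | CC(=O)/C=C(C)/C=O | intermediate
4 | methyl (2E)-3-methoxybut-2-enoate | CO/C(C)=C/C(=O)OC | starting material
5 | (1E)-1,3-dimethoxy-1-(trimethylsilyloxy)buta-1,3-diene | C=C(OC)/C=C(OC)/O[Si](C)(C)C | intermediate
6 | primary cycloadduct with C9 as methyl trimethylsilyl ketal (C9 epimers, not isolated) | O=C[C@@]1(C)[C@H](C(C)=O)CC(OC)=CC1(OC)O[Si](C)(C)C | intermediate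
7 | (1R,2R)-2-acetyl-4-methoxy-1-methyl-6-oxocyclohex-4-ene-1-carbaldehyde (formyl α, methyl β, acetyl β) | O=C[C@@]1(C)[C@H](C(C)=O)CC(OC)=CC1=O | intermediate
8 | (5S,6S)-6-ethenyl-3-methoxy-6-methyl-5-(prop-1-en-2-yl)cyclohex-2-en-1-one | C=C[C@@]1(C)[C@H](C(=C)C)CC(OC)=CC1=O | intermediate
9 | (1S,5S,6S)-6-ethenyl-3-methoxy-6-methyl-5-(prop-1-en-2-yl)cyclohex-2-en-1-ol (9β-OH) | C=C[C@@]1(C)[C@H](C(=C)C)CC(OC)=C[C@@H]1O | intermediate
10 | angelic acid | OC(=O)/C(C)=C\C | starting material
11 | angelic 2,4,6-trichlorobenzoic anhydride (not isolated) | O=C(OC(=O)/C(C)=C\C)c1c(Cl)cc(Cl)cc1Cl | intermediate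
12 | 9β-angelate of 9 | C=C[C@@]1(C)[C@H](C(=C)C)CC(OC)=C[C@@H]1OC(=O)/C(C)=C\C | intermediate
13 | 7α,8α-epoxide of 12 (7-methoxy epoxide, not isolated) | C=C[C@@]1(C)[C@H](C(=C)C)C[C@@]2(OC)O[C@H]2[C@@H]1OC(=O)/C(C)=C\C | intermediate
14 | (1R,2S,5S,6S)-6-ethenyl-2-hydroxy-6-methyl-3-oxo-5-(prop-1-en-2-yl)cyclohexyl (2Z)-2-methylbut-2-enoate (not isolated) | C=C[C@@]1(C)[C@H](C(=C)C)CC(=O)[C@@H](O)[C@@H]1OC(=O)/C(C)=C\C | intermediate
15 | 8α-triethylsilyl ether of 14 | C=C[C@@]1(C)[C@H](C(=C)C)CC(=O)[C@@H](O[Si](CC)(CC)CC)[C@@H]1OC(=O)/C(C)=C\C | intermediate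
16 | C6=C7 enol triflate of 15 | C=C[C@@]1(C)[C@H](C(=C)C)C=C(OS(=O)(=O)C(F)(F)F)[C@@H](O[Si](CC)(CC)CC)[C@@H]1OC(=O)/C(C)=C\C | intermediate
17 | 2-bromoacrylic acid | C=C(Br)C(=O)O | starting material
18 | 2-(trimethylsilyl)ethanol | C[Si](C)(C)CCO | starting material
19 | 2-(trimethylsilyl)ethyl 2-bromoacrylate | C=C(Br)C(=O)OCC[Si](C)(C)C | intermediate
20 | {3-oxo-3-[2-(trimethylsilyl)ethoxy]prop-1-en-2-yl}zinc bromide (not isolated) | C=C([Zn]Br)C(=O)OCC[Si](C)(C)C | intermediate
21 | C7-(acrylate-2-yl) diene with 8α-OSiEt3 and 9β-angelate | C=C[C@@]1(C)[C@H](C(=C)C)C=C(C(=C)C(=O)OCC[Si](C)(C)C)[C@@H](O[Si](CC)(CC)CC)[C@@H]1OC(=O)/C(C)=C\C | intermediate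
22 | 8α-allylic alcohol from 21 | C=C[C@@]1(C)[C@H](C(=C)C)C=C(C(=C)C(=O)OCC[Si](C)(C)C)[C@@H](O)[C@@H]1OC(=O)/C(C)=C\C | intermediate
23 | 6α,7α-epoxide of 22 (not isolated) | C=C[C@@]1(C)[C@H](C(=C)C)[C@H]2O[C@@]2(C(=C)C(=O)OCC[Si](C)(C)C)[C@@H](O)[C@@H]1OC(=O)/C(C)=C\C | intermediate
24 | CNP0114166.3 | C=C[C@@]1(C)[C@H](C(=C)C)[C@@H]2OC(=O)C(=C)[C@]2(O)[C@@H](O)[C@@H]1OC(=O)/C(C)=C\C | target

## Step count and risks

Total steps: 12. The longest linear sequence is 10 steps (1, 3, 4, 5, 6, 7, 8, 10, 11, 12).

**Step 3 (the proposed new step)** is the most likely to fail.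

- The diene could add to the formyl C=O in a hetero-Diels–Alder reaction.
- The reaction could stop at the open-chain Mukaiyama–Michael adduct.
- An uncatalysed background reaction could erode the ee.

The fallback uses known chemistry only. It sets out from 3 and comes back at 8. Methyl vinyl ketone with iPr3SiOTf and Et3N gives 2-(triisopropylsilyloxy)buta-1,3-diene F1. This acid-stable diene reacts with 3 under the triflimide-activated oxazaborolidine made from (S)-α,α-diphenylprolinol and o-tolylboronic acid. That is the established metal-free Lewis acid catalysis for Diels–Alder reactions of α-substituted enals with 2-silyloxydienes, and it gives the trans formyl/acetyl silyl enol ether F2. Double Wittig methylenation as in step 4 gives the divinyl-type silyl enol ether F3. Saegusa–Ito dehydrogenation with Pd(OAc)2 in MeCN gives 4-ethenyl-4-methyl-5-(prop-1-en-2-yl)cyclohex-2-en-1-one F4. Weitz–Scheffer epoxidation (H2O2, NaOH, MeOH) gives the 8α,9α-epoxy ketone F5. Isomerisation of the epoxy ketone with Pd(PPh3)4 and dppe in toluene gives the cyclohexane-1,3-dione F6. Acid-catalysed enol etherification (HC(OMe)3, MeOH, TsOH) at the carbonyl remote from the quaternary centre then gives 8.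

**Step 6** may fail because the neopentyl allylic alcohol is hindered and acid-labile, and forcing conditions can isomerise the angelate to the tiglate.

The fallback sets out from 9 and comes back at 12. It builds the Z alkene on the ester instead of transferring it. Alcohol 9 is acylated with the small acid 2-[bis(2,2,2-trifluoroethoxy)phosphoryl]propanoic acid (DCC, DMAP) to give the 9β-phosphonopropanoate F7. A Still–Gennari olefination (KN(SiMe3)2, 18-crown-6, acetaldehyde, THF, −78 °C) then gives the (Z)-2-methylbut-2-enoate 12.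

**Step 12** may fail because the carboxylate has to reach C6 in a geometrically tight closure, and the tertiary allylic C7–O bond may break instead.

The fallback sets out from 22 and comes back at 24. It replaces the anionic closure by a chelation-controlled one. The epoxidation is run alone and 23 is isolated. The ester is cleaved with tris(dimethylamino)sulfonium difluorotrimethylsilicate at −20 °C to give the 6α,7α-epoxy acid F8. Ti(OiPr)4 (1.2 equiv, CH2Cl2) then binds the 8-alkoxide, the epoxide oxygen and the carboxylate. It delivers the carboxylate to C6, which is the distal carbon favoured in titanium-mediated openings of 2,3-epoxy alcohols.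

## Further compounds

F1 | step 3 | 2-(triisopropylsilyloxy)buta-1,3-diene | C=CC(=C)O[Si](C(C)C)(C(C)C)C(C)C
F2 | step 3 | 6-acetyl-1-methyl-4-(triisopropylsilyloxy)cyclohex-3-ene-1-carbaldehyde (formyl α, methyl β, acetyl β) | O=C[C@@]1(C)[C@H](C(C)=O)CC(O[Si](C(C)C)(C(C)C)C(C)C)=CC1
F3 | step 3 | [4-ethenyl-4-methyl-5-(prop-1-en-2-yl)cyclohex-1-en-1-yl]oxy-triisopropylsilane (vinyl α, isopropenyl β) | C=C[C@@]1(C)[C@H](C(=C)C)CC(O[Si](C(C)C)(C(C)C)C(C)C)=CC1
F4 | step 3 | 4-ethenyl-4-methyl-5-(prop-1-en-2-yl)cyclohex-2-en-1-one (vinyl α, isopropenyl β) | C=C[C@@]1(C)[C@H](C(=C)C)CC(=O)C=C1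
F5 | step 3 | 8α,9α-epoxy ketone from F4 | C=C[C@@]1(C)[C@H](C(=C)C)CC(=O)[C@H]2O[C@@H]12
F6 | step 3 | 4-ethenyl-4-methyl-5-(prop-1-en-2-yl)cyclohexane-1,3-dione (vinyl α, isopropenyl β) | C=C[C@@]1(C)[C@H](C(=C)C)CC(=O)CC1=O
F7 | step 6 | 9β-{2-[bis(2,2,2-trifluoroethoxy)phosphoryl]propanoate} of 9 (epimers at the phosphonate carbon) | C=C[C@@]1(C)[C@H](C(=C)C)CC(OC)=C[C@@H]1OC(=O)C(C)P(=O)(OCC(F)(F)F)OCC(F)(F)F
F8 | step 12 | 6α,7α-epoxy acid from 23 | C=C[C@@]1(C)[C@H](C(=C)C)[C@H]2O[C@@]2(C(=C)C(=O)O)[C@@H](O)[C@@H]1OC(=O)/C(C)=C\C
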